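In early minutes X rises and falls, and the flask sits between runs already made, so I reckon only the correction from the birch run, setting by setting.

| flask | D | L | remark | time |
|---|---|---|---|---|
| birch | 17 mM | 37.5 mM | run made earlier |  |
| alder | 38 mM | 37.5 mM | run made earlier |  |
| maple | 25 mM | 75 mM | run made earlier |  |
| flask | 25 mM | 37.5 mM |  | 1.0 h |

| run | time / min | X / % | J / % | D / % |
|---|---|---|---|---|
| birch | 0.500 | 11.0 | 3.5 | 79.0 |
| birch | 1.00 | 13.5 | 7.6 | 64.0 |
| birch | 2.00 | 15.2 | 18.9 | 45.1 |
| birch | 5.00 | 11.0 | 36.5 | 16.6 |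
| birch | 10.0 | 7.8 | 45.1 | 5.9 |
| birch | 20.0 | 10.5 | 48.5 | 0.8 |
| birch | 50.0 | 6.0 | 45.0 | 0.2 |
| alder | 0.500 | 8.9 | 2.2 | 75.0 |
| alder | 1.00 | 12.7 | 6.4 | 56.4 |
| alder | 2.00 | 12.2 | 16.5 | 37.7 |
| alder | 5.00 | 6.2 | 25.3 | 16.4 |
| alder | 10.0 | 6.4 | 33.1 | 7.5 |
| alder | 20.0 | 7.2 | 37.5 | 1.7 |
| alder | 50.0 | 5.1 | 34.8 | 0 |
| maple | 0.500 | 17.8 | 6.0 | 65.9 |
| maple | 1.50 | 22.8 | 22.7 | 34.7 |
| maple | 5.00 | 12.2 | 46.7 | 5.6 |
| maple | 15.0 | 10.2 | 49.7 | 2.0 |
| maple | 50.0 | 8.8 | 49.9 | 0.2 |

(standard deviation of a reading: 1 percentage point)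

- in percentages every species weighs as the D in it: one Z counts as two
- on the list of suspects stand: D + L -> X + G; 2 D -> Z; X <-> Q; X <-> J

- time up to 1.0 h at which X stands highest, in min
- the amount of X, in percent of the D charged, at that time

Time first. By hand the question is whether X climbs again late, and it does not: the birch reading at 20.0 min is 10.5%, lower than its highest reading, 15.2% at 2.00 min. So the longest time allowed adds no correction.

Next D. More D should tilt D towards Z, whose suspect step takes D in pairs, and the highest reading does fall, to 12.7% in the alder run. Interpolating in c_D, I get the peak at the flask's c_D: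

15.2% + (12.7% − 15.2%) × 0.381 = 14.2%

Last L. More L should favour X, and maple shows by how much. I call the L-gain the rise of peak X from this figure to the maple reading, for the step in c_L from 37.5 mM to 75 mM:

22.8% − 14.2% = 8.6 percentage points

The flask needs none of it, since its c_L is 37.5 mM. Each reading carries 1 point.

My figure lies below the forecast's, which gives 14.5% at 1.5 min, holding that “only the first minutes matter”.

The flask gives 13.6% at 1.38 min, with D still at 52.8%, about half of its charge.

    D + L → X + G (k = 0.140 L mol⁻¹ s⁻¹)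
    2 D → Z (k = 0.0840 L mol⁻¹ s⁻¹)
    X ⇌ Q (K = 2.80, k = 0.00500 s⁻¹)
    X ⇌ J (K = 5.70, k = 0.0140 s⁻¹)

The L-gain was measured from my figure, not from this result, so for the neighbouring flask, which holds 94 mM of L, I add it to my figure, scaled in proportion to the step in c_L and carried past the maple charge:

14.2% + 8.6 points × 1.51 = 27.1%

That neighbour, at 3.76 equiv of L, reaches 26.8%, and it ends with D, the limiting reagent, at 0% and J at 51.5%.

(Readings and results stem from a simulated flask for an exercise; the scatter is artificial.)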